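(The readings were computed from invented constants, and the scatter is random.)

The left-handed substrate in oak cannot have kept its opening pace: it falls at a mean 24.4 mM/h up to 0.667 h, yet its reading differs by 1.1 percentage points between 3.00 h and 10.0 h, against a scatter of 1 point.

| flask | left-handed substrate | right-handed substrate | partner | protic impurity | catalyst | remark | time |
|---|---|---|---|---|---|---|---|
| oak | 20 mM | 20 mM | 40 mM | 6 mM | 16 µM | run made earlier |  |
| alder | 20 mM | 20 mM | 40 mM | 6 mM | 36 µM | run made earlier |  |
| maple | 40 mM | 40 mM | 40 mM | 6 mM | 24 µM | run made earlier |  |
| flask | 20 mM | 20 mM | 40.0 mM | 6.00 mM | 24 µM |  | 12 h |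

| run | time / h | right-handed substrate / % | left-handed substrate / % |
|---|---|---|---|
| oak | 0.667 | 46.2 | 9.3 |
| oak | 2.00 | 47.1 | 7.3 |
| oak | 3.00 | 48.3 | 5.6 |
| oak | 5.00 | 47.4 | 5.9 |
| oak | 8.00 | 47.5 | 6.5 |
| oak | 10.0 | 46.8 | 6.7 |
| alder | 0.833 | 45.9 | 1.3 |
| alder | 1.33 | 45.0 | 2.1 |
| alder | 2.00 | 44.9 | 1.4 |
| alder | 4.00 | 44.8 | 1.7 |
| alder | 6.00 | 43.9 | 1.2 |
| alder | 10.0 | 44.8 | 0.4 |
| maple | 2.00 | 49.2 | 14.0 |
| maple | 4.00 | 49.2 | 13.8 |
| maple | 6.00 | 47.2 | 14.1 |
| maple | 8.00 | 47.4 | 13.4 |
| maple | 10.0 | 48.9 | 15.0 |

(standard deviation of a reading: 1 percentage point)

- catalyst is single-handed; left-handed substrate and right-handed substrate are mirror images of each other, charged as a racemate, each of them at the stated concentration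
- on the list of suspects stand: partner + catalyst + left-handed substrate -> catalyst + left-handed product; partner + catalyst + right-handed substrate -> catalyst + right-handed product; left-handed product <-> right-handed product; 2 partner -> self-condensation product; partner + protic impurity -> quenched reagent

1. whether the excess of right-handed substrate over left-handed substrate among what is left of the two reaches 80% by 12 h (no / yes)
2. the highest excess of right-handed substrate over left-handed substrate among what is left of the two up to 12 h

I replace each curve by the mean of its late readings, from 3.00 h in oak and from 0.833 h in alder, and multiply the part of the two substrates reacted by their joint charge. That gives 18.5 mM in oak and 21.5 mM in alder, each out of 40 mM of partner, which I read as the limiting reagent. The flask's catalyst is the geometric mean of theirs, 24.0 µM, so on log catalyst I expect the mean of the two, 20.0 mM. This is the useful partner, the partner that ends on a substrate.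

The same mean puts the left-handed substrate at 3.76%, so my end excess is 84.9%, higher than 80%.

The forecast says yes with a top of 87%, higher than mine, holding that “the plateau comes from running out of partner, not from slow reaction”.

The flask gives yes and 89.0%.

    partner + catalyst + left-handed substrate → catalyst + left-handed product (k = 3.30 × 10⁵ /M²/min)
    partner + catalyst + right-handed substrate → catalyst + right-handed product (k = 8000 /M²/min)
    left-handed product ⇌ right-handed product (k = 0.0340 /min)
    2 partner → self-condensation product (k = 1.80 /M/min)
    partner + protic impurity → quenched reagent (k = 3.60 /M/min)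

Partner in the flask stands at 1.95% of its charge at 1.20 h. The products hold a useful partner of 20.3 mM at 12.0 h. In the run with twice the protic impurity and all other amounts as in the flask, the excess at the end is 79.9%, level with the mark. Taking the right-handed substrate at this flask's 46.6%, that excess means 5.20% left-handed substrate and a useful partner of 19.3 mM, which is 1.00 mM below this flask's.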